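The flask at 0.250 equiv of other conformer cannot be read off either earlier run, since it holds more other conformer than both, and the decision on a stop at 25 h needs the share of the charge still unconverted at that time.

| flask | substrate | other conformer | remark | time |
|---|---|---|---|---|
| north-west | 10 mM | 0.12 equiv | run made earlier |  |
| north | 10 mM | 0.19 equiv | run made earlier |  |
| flask | 10 mM | 0.250 equiv |  | 25 h |

- north-west (time / h: other conformer / %, substrate / %, target / %): 4.00: 10.3, 79.2, 9.8; 10.0: 7.6, 66.5, 21.9; 20.0: 5.7, 49.9, 37.4; 30.0: 3.0, 35.4, 50.0
- north (time / h: other conformer / %, substrate / %, target / %): 8.00: 10.7, 66.2, 16.0; 15.0: 9.0, 53.8, 27.6; 25.0: 5.7, 39.8, 42.3; 30.0: 4.4, 34.1, 47.9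

(standard deviation of a reading: 0.5 percentage points)

- steps under discussion: substrate <-> other conformer; substrate -> target; other conformer -> isomer of the product; target <-> isomer of the product

- other conformer present at 25 h, in percent of the substrate and other conformer together charged
- substrate present at 25 h, in percent of the substrate and other conformer together charged
- target present at 25 h, in percent of the substrate and other conformer together charged

The useful quantity is the pool, the fraction of the charge still present as substrate or other conformer, since exchange between those two moves charge inside the pool and leaves its sum unchanged. If the pool falls in proportion to itself, integration gives pool = exp(−kt). At 30.0 h the pool reads 38.4 % in the north-west run and 38.5 % in the north run, each reading scattering by 0.5 percentage points, so the two charges give 0.0319 h⁻¹ and 0.0318 h⁻¹. Their mean, 0.0319 h⁻¹, is the pool constant, an apparent first-order rate constant for loss of the charge from the pool. On this reckoning the pool of the flask halves at 21.8 h and stands at 45.1 % at 25 h, which is later than the halving, so a stop at that time is to be weighed with that share of the charge still unconverted.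

The forecast gives 6.8 % of other conformer, 37.9 % of substrate and 41 % of target, noting that “The substrate-plus-conformer pool decays at about 0.031 per hour in both runs”, where the reckoning here has 0.0319 h⁻¹.

The flask gives 6.75 % of other conformer, 38.0 % of substrate and 40.2 % of target, a pool of 44.8 % against the reckoned 45.1 %.

    substrate ⇌ other conformer (K = 1.10, k = 0.00220 h⁻¹)
    substrate → target (k = 0.0280 h⁻¹)
    other conformer → isomer of the product (k = 0.0520 h⁻¹)
    target ⇌ isomer of the product (K = 0.140, k = 6.30 × 10⁻⁴ h⁻¹)

Of its own charge, the flask keeps 47 % of the substrate and 34 % of the other conformer at 25 h. Read instead at 10 h, the same flask has a reckoned pool of 72.7 %, and it holds 72.2 %.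

(The numbers in the tables come from a simulation with constants of no real substance, noise included.)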